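**Retrosynthetic overview**
- The all-E triene is cut between its first and second alkene: a Heck coupling of a ring-bound vinyl group with a bromodienamide that already carries the aminocyclopentenone (C5N) unit.
- The ring enamide C–N bond is cut next: copper-catalysed amidation of a 2-iodoenone with the primary (2E,4E,6R)-dienamide.
- The cis-4,5-diol comes from an achiral 4-hydroxy-4-vinylcyclohexadienone by an organocatalytic, desymmetrising boronate oxa-Michael addition that sets both ring stereocentres at once.
- The dienamide comes from Horner–Wadsworth–Emmons olefination, cross-metathesis and a copper-catalysed asymmetric allylic methylation that sets C6. The bromodienamide comes from glutaconaldehyde and cyclopentane-1,3-dione.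
- No carbocycle is built. The six-membered ring enters as quinone monoketal and is elaborated first; the five-membered ring enters as cyclopentane-1,3-dione on the lower fragment. The only ring closed is the transient dioxaborolane of the key step.

Assumption: the SMILES is read literally, so side-chain C6 is R and the ring carbinols are 4S,5R (enone numbering), which places the two hydroxyls cis; the C5N unit is drawn as its enol.
Assumption: the sense of induction of the chiral catalysts in steps 2 and 12 is assigned by analogy; both are available in the antipodal or pseudo-enantiomeric form, and the correct one is fixed by an ee and rotation check on 3 and 22.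

**Route**

Step 1
Reactants: 1 (E)-hept-2-en-1-ol
Product: 2 (E)-1-bromohept-2-ene
Conditions: PBr3 (0.4 equiv), pyridine (cat.), Et2O, −10 → 0 °C
Reagents that add atoms: phosphorus tribromide BrP(Br)Br
Why: SN2 displacement of the phosphite ester of a primary allylic alcohol (classical PBr3 bromination) keeps the E alkene.

Step 2
Reactants: 2 (E)-1-bromohept-2-ene
Product: 3 (R)-3-methylhept-1-ene
Conditions: MeMgBr (1.2 equiv), CuBr·SMe2 (1 mol %), (R,Rp)-Taniaphos (1.2 mol %), CH2Cl2, −75 °C
Reagents that add atoms: methylmagnesium bromide C[Mg]Br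
Why: copper-catalysed asymmetric allylic alkylation (SN2′) of the linear bromide gives the branched alkene, and the ferrocenyl diphosphine controls the face of attack so that the new stereocentre (future side-chain C6) is R.

Step 3
Reactants: 3 (R)-3-methylhept-1-ene; 4 methacrolein
Product: 5 (2E,4R)-2,4-dimethyloct-2-enal
Conditions: second-generation Hoveyda–Grubbs catalyst RuCl2(H2IMes)(=CH-2-iPrOC6H4) (5 mol %), 4 (8 equiv), CH2Cl2, 40 °C
Reagents that add atoms: none
Why: olefin cross-metathesis of a terminal alkene with excess methacrolein gives the trisubstituted E enal under thermodynamic control and does not touch the allylic stereocentre.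

Step 4
Reactants: 5 (2E,4R)-2,4-dimethyloct-2-enal; 6 diethyl (2-amino-2-oxoethyl)phosphonate
Product: 7 (2E,4E,6R)-4,6-dimethyldeca-2,4-dienamide
Conditions: LiCl, DBU, MeCN, 0 °C → rt
Reagents that add atoms: none
Why: Horner–Wadsworth–Emmons olefination under mild Masamune–Roush conditions gives the E acrylamide without epimerising the γ-stereocentre.

Step 5
Reactants: 8 pyridine–sulfur trioxide complex
Product: 9 potassium (1E,3E)-5-oxopenta-1,3-dien-1-olate
Conditions: KOH (aq.), −20 → 40 °C
Reagents that add atoms: potassium hydroxide [K+].[OH-]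
Why: hydroxide ring-opening of the N-sulfonated pyridinium (Zincke-type ring opening) is the standard preparation of the glutaconaldehyde enolate.

Step 6
Reactants: 9 potassium (1E,3E)-5-oxopenta-1,3-dien-1-olate
Product: 10 (2E,4E)-5-bromopenta-2,4-dienal
Conditions: PPh3, Br2, CH2Cl2, 0 °C → rt
Reagents that add atoms: bromine BrBr
Why: Appel-type O-activation of the vinylogous formate enolate by Ph3PBr2 followed by addition–elimination of bromide gives the ω-bromodienal, which settles as the E,E isomer.

Step 7
Reactants: 10 (2E,4E)-5-bromopenta-2,4-dienal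
Product: 11 (2E,4E)-5-bromopenta-2,4-dienoic acid
Conditions: NaClO2, NaH2PO4, 2-methylbut-2-ene, t-BuOH/H2O, 0 °C → rt
Reagents that add atoms: sodium chlorite [Na+].[O-]Cl=O
Why: Pinnick oxidation converts the enal into the acid without touching the diene or the vinyl bromide, because the hypochlorite by-product is scavenged.

Step 8
Reactants: 12 cyclopentane-1,3-dione
Product: 13 2-(hydroxyimino)cyclopentane-1,3-dione
Conditions: NaNO2, aq. HCl, 0 °C
Reagents that add atoms: sodium nitrite [Na+].[O-]N=O
Why: electrophilic nitrosation at the enolic C2 of the 1,3-dione followed by tautomerisation gives the oxime.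

Step 9
Reactants: 13 2-(hydroxyimino)cyclopentane-1,3-dione
Product: 14 2-amino-3-hydroxycyclopent-2-en-1-one hydrochloride
Conditions: H2 (1 atm), Pd/C (10 wt %), HCl, MeOH, rt
Reagents that add atoms: hydrogen chloride Cl
Why: catalytic hydrogenation of the oxime gives the amine, which is trapped as its hydrochloride so that it cannot self-condense.

Step 10
Reactants: 11 (2E,4E)-5-bromopenta-2,4-dienoic acid; 14 2-amino-3-hydroxycyclopent-2-en-1-one hydrochloride
Product: 16 (2E,4E)-5-bromo-N-(2-hydroxy-5-oxocyclopent-1-en-1-yl)penta-2,4-dienamide, via acid chloride 15 (not isolated)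
Conditions: (COCl)2, DMF (cat.), CH2Cl2, 0 °C; then 14, Et3N, CH2Cl2, −20 °C → rt
Reagents that add atoms: oxalyl chloride ClC(=O)C(Cl)=O (chlorine of 15 only)
Why: acid chloride formation and N-acylation of the liberated amine give the vinylogous-acid amide (any O-acyl isomer transfers to nitrogen), and the vinyl bromide is inert.

Step 11
Reactants: 17 4,4-dimethoxycyclohexa-2,5-dien-1-one
Product: 19 4-ethenyl-4-hydroxycyclohexa-2,5-dien-1-one, via ketal carbinol 18 (not isolated)
Conditions: CH2=CHMgBr, THF, −78 °C; then 10% aq. oxalic acid, THF, 0 °C → rt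
Reagents that add atoms: vinylmagnesium bromide C=C[Mg]Br; water O
Why: Grignard 1,2-addition to the cross-conjugated ketone of the quinone monoketal followed by mild ketal hydrolysis gives the achiral, prochiral p-quinol.

Step 12
Reactants: 19 4-ethenyl-4-hydroxycyclohexa-2,5-dien-1-one
Product: 22 (4S,5R)-4-ethenyl-4,5-dihydroxycyclohex-2-en-1-one, via boronic hemiester 20 (not isolated), via cyclic phenylboronate 21 (not isolated)
Conditions: PhB(OH)2 (1.3 equiv), 9-amino(9-deoxy)epi-quinine 3,5-bis(trifluoromethyl)phenyl thiourea (10 mol %), 4 Å MS, toluene, 23 °C; then pinacol (3 equiv), THF/H2O, rt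
Reagents that add atoms: phenylboronic acid OB(O)c1ccccc1
Why: Proposed new method: the tertiary OH of 19 condenses with PhB(OH)2 to hemiester 20, the quinuclidine nitrogen of the bifunctional catalyst binds boron to give a chiral ate complex whose B–OH oxygen is the nucleophile while the thiourea hydrogen-bonds the dienone carbonyl, so the tethered hydroxide equivalent can only reach C3 or C5 on the face of the quinol oxygen (cis fusion is enforced) and the catalyst selects one of the two enantiotopic enone arms, setting C4 (S) and C5 (R) in a single desymmetrising intramolecular oxa-Michael addition before pinacol releases the diol; the closest known reaction types are the amine–thiourea-catalysed boronate oxy-Michael addition of acyclic γ-hydroxy enones and bifunctional-catalyst desymmetrisations of cyclohexadienones by tethered O- or N-nucleophiles, and the pseudo-enantiomeric epi-quinidine catalyst is used if the sense proves opposite.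

Step 13
Reactants: 22 (4S,5R)-4-ethenyl-4,5-dihydroxycyclohex-2-en-1-one
Product: 23 (4S,5R)-4-ethenyl-4,5-dihydroxy-2-iodocyclohex-2-en-1-one
Conditions: I2, pyridine/CH2Cl2 (1:1), 0 °C → rt
Reagents that add atoms: iodine [I][I]
Why: Johnson α-iodination (Baylis–Hillman-type addition of pyridine, iodination of the enolate, elimination) functionalises only the enone α-carbon, and the weakly basic medium leaves the β-hydroxy ketone and both stereocentres intact.

Step 14
Reactants: 23 (4S,5R)-4-ethenyl-4,5-dihydroxy-2-iodocyclohex-2-en-1-one; 7 (2E,4E,6R)-4,6-dimethyldeca-2,4-dienamide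
Product: 24 (2E,4E,6R)-N-[(3S,4R)-3-ethenyl-3,4-dihydroxy-6-oxocyclohex-1-en-1-yl]-4,6-dimethyldeca-2,4-dienamide
Conditions: CuI (10 mol %), trans-N,N′-dimethylcyclohexane-1,2-diamine (20 mol %), K3PO4, 1,4-dioxane, 45 °C, Ar
Reagents that add atoms: none
Why: Goldberg-type copper/diamine amidation of the activated α-iodoenone is N-selective in the presence of free hydroxyls, and the mild heterogeneous base at low temperature should spare the β-hydroxy ketone.

Step 15
Reactants: 24 (2E,4E,6R)-N-[(3S,4R)-3-ethenyl-3,4-dihydroxy-6-oxocyclohex-1-en-1-yl]-4,6-dimethyldeca-2,4-dienamide; 16 (2E,4E)-5-bromo-N-(2-hydroxy-5-oxocyclopent-1-en-1-yl)penta-2,4-dienamide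
Product: 25 (2E,4E,6R)-N-[(3S,4R)-3,4-dihydroxy-3-{(1E,3E,5E)-7-[(2-hydroxy-5-oxocyclopent-1-en-1-yl)amino]-7-oxohepta-1,3,5-trien-1-yl}-6-oxocyclohex-1-en-1-yl]-4,6-dimethyldeca-2,4-dienamide
Conditions: Pd(OAc)2 (10 mol %), Bu4NCl, NaHCO3, DMF, 40 °C, dark; work-up at pH 4
Reagents that add atoms: none
Why: Mizoroki–Heck vinylation under ligand-free Jeffery conditions adds the dienyl group (geometry retained) to the terminal vinyl carbon, and because the carbinol carbon is quaternary β-hydride elimination can only give the new E alkene, so the all-E triene forms without touching the stereocentres.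

**Compound list**
1 | (E)-hept-2-en-1-ol | CCCC/C=C/CO | starting material
2 | (E)-1-bromohept-2-ene | CCCC/C=C/CBr | intermediate
3 | (R)-3-methylhept-1-ene | CCCC[C@@H](C)C=C | intermediate
4 | methacrolein (2-methylprop-2-enal) | CC(=C)C=O | starting material
5 | (2E,4R)-2,4-dimethyloct-2-enal | CCCC[C@@H](C)/C=C(C)/C=O | intermediate
6 | diethyl (2-amino-2-oxoethyl)phosphonate | CCOP(=O)(CC(N)=O)OCC | starting material
7 | (2E,4E,6R)-4,6-dimethyldeca-2,4-dienamide | CCCC[C@@H](C)/C=C(C)/C=C/C(N)=O | intermediate
8 | pyridine–sulfur trioxide complex (pyridinium-1-sulfonate) | [O-]S(=O)(=O)[n+]1ccccc1 | starting material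
9 | potassium (1E,3E)-5-oxopenta-1,3-dien-1-olate (glutaconaldehyde potassium salt) | [K+].[O-]/C=C/C=C/C=O | intermediate
10 | (2E,4E)-5-bromopenta-2,4-dienal | Br/C=C/C=C/C=O | intermediate
11 | (2E,4E)-5-bromopenta-2,4-dienoic acid | Br/C=C/C=C/C(O)=O | intermediate
12 | cyclopentane-1,3-dione | O=C1CCC(=O)C1 | starting material
13 | 2-(hydroxyimino)cyclopentane-1,3-dione | ON=C1C(=O)CCC1=O | intermediate
14 | 2-amino-3-hydroxycyclopent-2-en-1-one hydrochloride | Cl.NC1=C(O)CCC1=O | intermediate
15 | (2E,4E)-5-bromopenta-2,4-dienoyl chloride | Br/C=C/C=C/C(Cl)=O | intermediate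
16 | (2E,4E)-5-bromo-N-(2-hydroxy-5-oxocyclopent-1-en-1-yl)penta-2,4-dienamide | Br/C=C/C=C/C(=O)NC1=C(O)CCC1=O | intermediate
17 | 4,4-dimethoxycyclohexa-2,5-dien-1-one | COC1(OC)C=CC(=O)C=C1 | starting material
18 | 1-ethenyl-4,4-dimethoxycyclohexa-2,5-dien-1-ol | COC1(OC)C=CC(O)(C=C)C=C1 | intermediate
19 | 4-ethenyl-4-hydroxycyclohexa-2,5-dien-1-one | O=C1C=CC(O)(C=C)C=C1 | intermediate
20 | (1-ethenyl-4-oxocyclohexa-2,5-dien-1-yl) hydrogen phenylboronate | O=C1C=CC(OB(O)c2ccccc2)(C=C)C=C1 | intermediate
21 | (3aR,7aS)-7a-ethenyl-2-phenyl-3a,4-dihydro-1,3,2-benzodioxaborol-5(7aH)-one (cis-fused) | C1=C[C@]2(C=C)OB(c3ccccc3)O[C@@H]2CC1=O | intermediate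
22 | (4S,5R)-4-ethenyl-4,5-dihydroxycyclohex-2-en-1-one (cis-diol) | O=C1C=C[C@@](O)(C=C)[C@H](O)C1 | intermediate
23 | (4S,5R)-4-ethenyl-4,5-dihydroxy-2-iodocyclohex-2-en-1-one | IC1=C[C@@](O)(C=C)[C@H](O)CC1=O | intermediate
24 | (2E,4E,6R)-N-[(3S,4R)-3-ethenyl-3,4-dihydroxy-6-oxocyclohex-1-en-1-yl]-4,6-dimethyldeca-2,4-dienamide | CCCC[C@@H](C)/C=C(C)/C=C/C(=O)NC1=C[C@@](O)(C=C)[C@H](O)CC1=O | intermediate
25 | (2E,4E,6R)-N-[(3S,4R)-3,4-dihydroxy-3-{(1E,3E,5E)-7-[(2-hydroxy-5-oxocyclopent-1-en-1-yl)amino]-7-oxohepta-1,3,5-trien-1-yl}-6-oxocyclohex-1-en-1-yl]-4,6-dimethyldeca-2,4-dienamide | CCCC[C@@H](C)/C=C(C)/C=C/C(=O)NC1=C[C@@](O)(/C=C/C=C/C=C/C(=O)NC2=C(O)CCC2=O)[C@H](O)CC1=O | target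

**Step count and risks**

Total step count: 15. Longest linear sequence: 6 (steps 1, 2, 3, 4, 14, 15). The core branch (steps 11–15) and the lower-chain branch (steps 5, 6, 7, 10, 15) are 5 each.

The three steps most likely to fail:

Step 12 (the proposed desymmetrising boronate oxa-Michael addition). The risks are slow hemiester formation at the tertiary alcohol and insufficient discrimination of the two enone arms. The fallback uses known chemistry of a different kind, a chiral Brønsted acid acetalisation/oxa-Michael cascade. It sets out from 19: treatment with 3-phenylpropanal and a chiral BINOL-derived phosphoric acid (TRIP type, antipode chosen for the 4S,5R series) in toluene forms the hemiacetal at the quinol oxygen, which closes enantioselectively onto one enone arm. This gives the cis-fused dioxolane (3aR,7aS)-7a-ethenyl-2-(2-phenylethyl)-3a,4-dihydro-1,3-benzodioxol-5(7aH)-one F1, enriched by recrystallisation if needed. Mild acid hydrolysis of the acetal (aq. TFA, THF, 0 °C) then comes back to the route at 22.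

Step 14 (copper amidation on the unprotected β-hydroxy ketone). The risks are retro-aldol cleavage, dehydration or copper chelation by the cis-diol. The fallback masks the diol for the two functionalisation steps. It sets out from 22: 2,2-dimethoxypropane and PPTS in acetone give the acetonide (3aR,7aS)-7a-ethenyl-2,2-dimethyl-3a,4-dihydro-1,3-benzodioxol-5(7aH)-one F2. Iodine/pyridine gives (3aR,7aS)-7a-ethenyl-6-iodo-2,2-dimethyl-3a,4-dihydro-1,3-benzodioxol-5(7aH)-one F3. CuI/diamine/K3PO4 coupling with 7 gives (2E,4E,6R)-N-[(3aR,7aS)-7a-ethenyl-2,2-dimethyl-5-oxo-3a,4,5,7a-tetrahydro-1,3-benzodioxol-6-yl]-4,6-dimethyldeca-2,4-dienamide F4. Acetonide hydrolysis (aq. AcOH, THF, 40 °C), done before the acid-sensitive triene is present, comes back to the route at 24.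

Step 15 (late-stage Heck coupling on a hindered vinyl carbinol with both partners unprotected). The risks are low conversion or polyene isomerisation. The fallback replaces the Heck reaction by a metathesis/cross-coupling pair. It sets out from 24: cross-metathesis with vinylboronic acid pinacol ester (second-generation Hoveyda–Grubbs catalyst, CH2Cl2, 40 °C) gives the E-alkenylboronate (2E,4E,6R)-N-[(3S,4R)-3,4-dihydroxy-6-oxo-3-[(E)-2-(4,4,5,5-tetramethyl-1,3,2-dioxaborolan-2-yl)ethenyl]cyclohex-1-en-1-yl]-4,6-dimethyldeca-2,4-dienamide F5. Suzuki–Miyaura coupling of F5 with 16 (Pd(PPh3)4, aq. K3PO4, THF, rt) comes back to the route at 25.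

**Further compounds**
F1 | step 12 | (3aR,7aS)-7a-ethenyl-2-(2-phenylethyl)-3a,4-dihydro-1,3-benzodioxol-5(7aH)-one (acetal carbon unassigned) | C1=C[C@]2(C=C)OC(CCc3ccccc3)O[C@@H]2CC1=O
F2 | step 14 | (3aR,7aS)-7a-ethenyl-2,2-dimethyl-3a,4-dihydro-1,3-benzodioxol-5(7aH)-one | C1=C[C@]2(C=C)OC(C)(C)O[C@@H]2CC1=O
F3 | step 14 | (3aR,7aS)-7a-ethenyl-6-iodo-2,2-dimethyl-3a,4-dihydro-1,3-benzodioxol-5(7aH)-one | IC1=C[C@]2(C=C)OC(C)(C)O[C@@H]2CC1=O
F4 | step 14 | (2E,4E,6R)-N-[(3aR,7aS)-7a-ethenyl-2,2-dimethyl-5-oxo-3a,4,5,7a-tetrahydro-1,3-benzodioxol-6-yl]-4,6-dimethyldeca-2,4-dienamide | CCCC[C@@H](C)/C=C(C)/C=C/C(=O)NC1=C[C@]2(C=C)OC(C)(C)O[C@@H]2CC1=O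
F5 | step 15 | (2E,4E,6R)-N-[(3S,4R)-3,4-dihydroxy-6-oxo-3-[(E)-2-(4,4,5,5-tetramethyl-1,3,2-dioxaborolan-2-yl)ethenyl]cyclohex-1-en-1-yl]-4,6-dimethyldeca-2,4-dienamide | CCCC[C@@H](C)/C=C(C)/C=C/C(=O)NC1=C[C@@](O)(/C=C/B2OC(C)(C)C(C)(C)O2)[C@H](O)CC1=O
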